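Wednesday's flask reads 15.7% of the solid substrate charged as target, the mean of its readings from 4.00 min to 10.0 min. Those readings span 1.7 percentage points with a scatter of 1 point per reading, so I see neither climb nor fall.

| flask | solid substrate | coupling partner | remark | time |
|---|---|---|---|---|
| Wednesday's | 0.093 M | 0.70 equiv | the very flask that is asked about, followed so far |  |
| flask | 0.093 M | 0.700 equiv |  | 20 min |

Wednesday's run (percent of the solid substrate charged): time / min: target / % = 0.500: 3.1; 1.50: 6.5; 3.00: 15.3; 4.00: 16.6; 6.00: 15.8; 8.00: 14.9; 10.0: 15.4

(each reading ± 1 percentage point)

- given per volume of solution although it is solid: solid substrate
- at the start none of the solid substrate is in solution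

- eta: doubling the dissolution coefficient of the solid substrate, all else as stated
- alpha: doubling the amount of coupling partner, all else as stated
- beta: doubling the solubility of the solid substrate, all else as stated

- how much target there is at 20 min, in percent of the solid substrate charged
- the change that raises the amount of target at 20 min, in percent of the solid substrate charged most ("none" if none brings more than 2 percentage points) (eta / alpha / beta / none)
- amount of target at 20 min, in percent of the solid substrate charged, after beta

How much of the possible target is this? Coupling partner is the limiting reagent at 0.700 equiv, so I divide the plateau by that charge and get 22.4%. I carry this as the limiting share, the part of the smaller charge that ends as target. On this scale an even split between target and one other product stands at 0.5. The reading lies below that, at about a quarter, so on this reading more of the partner's charge is not target than is target.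

What moves the plateau, then? I hold the share fixed and change the smaller charge. Alpha takes the partner to 1.40 equiv, so the solid substrate becomes the smaller charge, and with the share held I reckon target at 22.4% of it, an estimated gain of 6.7 points. Eta and beta change no charge, so I expect 15.7% after either. My reckoning is therefore 15.7% at 20 min, alpha as best, and 15.7% after beta.

The forecast gives 15.5%, alpha and, unlike mine, 28% after beta, on this ground: “Doubling solubility doubles the dissolved level and the dissolution driving force”.

This flask gives 15.8% at 20 min, alpha is best with a gain of 5.7 points, and beta gives 16.5%.

    solid substrate ⇌ dissolved substrate, rate k1*(cs1 - [dissolved substrate]) while solid is left; crystals form when [dissolved substrate] > cs1 (solubility = 46.0 mM, k = 0.00798 s⁻¹)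
    dissolved substrate + coupling partner → target (k = 11.8 L mol⁻¹ s⁻¹)
    target ⇌ isomer of the product (K = 2.98, k = 0.116 s⁻¹)
    solid substrate + target → side product (k = 0.0771 L mol⁻¹ s⁻¹)

At 20.0 min this flask has 0% of its coupling partner left and holds 47.0% as isomer of the product. Its limiting share comes to 22.6%. In the neighbour with 1.80 equiv of partner, the solid substrate is the charge that runs out first, with 0% left. The carried share of that whole charge is 22.4%, and that neighbour holds 21.5% of target.

(All runs come from a simulation from invented constants, noise included.)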